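A reading at 5.0 min comes late for target in this flask: the south run, with the same partner charge, had already fallen from 30.3 % at 1.00 min to 10.7 % at 4.00 min.

| setting | north-east | north-west | south | flask |
|---|---|---|---|---|
| substrate | 2 mM | 2 mM | 1 mM | 2.0 mM |
| partner | 2 mM (fed, over 30 s) | 8 mM (fed, over 30 s) | 4 mM (fed, over 30 s) | 4.00 mM (fed, over 30 s) |
| free catalyst | 100 µM | 100 µM | 100 µM | 100 µM |
| impurity | 14 µM | 14 µM | 14 µM | 14 µM |
| remark | run made earlier | run made earlier | run made earlier |  |
| time |  |  |  | 5.0 min |

- north-east (time / min: target / %): 0.333: 4.0; 0.500: 9.6; 0.667: 14.7; 1.00: 20.8; 1.50: 20.8; 2.50: 17.1; 4.00: 10.4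
- north-west (time / min: target / %): 0.333: 13.9; 0.500: 24.7; 0.667: 31.7; 1.00: 36.0; 1.50: 34.6; 2.50: 20.9; 4.00: 11.0
- south (time / min: target / %): 0.333: 7.0; 0.667: 24.6; 1.00: 30.3; 2.00: 27.6; 4.00: 10.7

(standard deviation of a reading: 0.5 percentage points)

1. time up to 5.0 min at which target stands highest
2. the amount of target, in percent of the substrate charged, at that time

I order the readings by time. The feed comes first, over in 30 s, sooner than the south peak, so in this flask the partner is in while target is still climbing. Then the tail: the last south readings halve target in about 1.46 min, short against 5.0 min. A late reading therefore shows the tail.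

The last rung is the balance of substrate, the limiting reagent in this flask, charged in less than the partner. I carry the partner reserve, 2.00 mM here, the partner charge less the substrate charge: what stands of partner once each substrate has taken one partner, if they pair one to one. The reserves of the north-east, south and north-west runs are 0 mM, 3.00 mM and 6.00 mM, and their highest readings rise with them: 20.8 %, 30.3 %, 36.0 %. Yet the north-west run still falls to 11.0 % at 4.00 min, so target has a loss that a partner shortage does not explain.

This flask has the south partner charge but a smaller reserve, so I place its peak just under the south reading, a little after 1.00 min. The forecast says 28.5 % at 1.15 min, with the runs peaking “just after the feed ends”; its height stands 1.8 percentage points lower than that south reading.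

The flask gives 30.2 % at 1.23 min, a height 1.7 points higher than the forecast's.

    target ⇌ isomer of the product (K = 22.0, k = 0.0190 s⁻¹)
    partner + free catalyst + intermediate → free catalyst + target (k = 2.20 × 10⁵ M⁻² s⁻¹)
    free catalyst + impurity → spent catalyst (k = 32000 M⁻¹ s⁻¹)
    substrate + free catalyst ⇌ free catalyst + intermediate (K = 0.590, k = 290 M⁻¹ s⁻¹)

So this flask is best read near 1.23 min. Without the loss of target to isomer of the product its best stands at 96.1 % instead of 30.2 %. Partner is no shortage here: it stands at 72.6 % of its charge at the best time and at 50.0 % after 50.0 min, the 50.0 % that the reserve gives. With 8.0 mM of substrate the reserve turns negative, −4.00 mM, and partner is down to 0.0353 % at 5.00 min, so substrate and intermediate together keep 50.0 %, the 50.0 % that has no partner.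

The readings were computed with constants of no real substance; the scatter is artificial.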